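The route disconnects ring B at the C6–C8 bond. The quaternary carbon C8, common to rings B, C and D, sits para to the oxygen on C12 in ring C, so ring C is carried as a eugenol-derived phenol and C8 is alkylated with loss of aromaticity. In one operation PhI(OAc)2 oxidises the C12 phenol, the tethered C6 malonate bonds to C8, ring B closes, the C8 stereocentre is set and ring C emerges as a 12-oxo-13-methoxy dienone ready for ring D. The precursor is a ring A Δ1-ene 19,10-lactone bearing the aryl group on C10, a silyl ether on C3 and a malonate on C5.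

Key step: step 17

Remark (numbering): gibberellin numbering is used for every intermediate (ring A = C1–C5, C10; C18 = methyl on C4; C19 = carboxyl carbon on C4; aryl ring = C8, C9, C11–C14; allyl = C15–C17); β is the face of ring A that carries C18 and the C3 oxygen, α the face that carries C19.

Remark (assumption): the auxiliary in step 4 is taken to direct methylation so that (R)-2-(methoxymethyl)pyrrolidine gives the C4 configuration drawn; if the sense is the opposite, the commercial (S)-auxiliary is used and nothing else changes.

Remark (precursor design): three choices shape the precursor and the steps after the key step.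
- The two malonate esters are different (methyl and 2-(trimethylsilyl)ethyl), so the surviving C7 ester falls to fluoride; a C7 methyl ester cannot be hydrolysed next to the base-labile Δ1-ene lactone. C6 of 21–26 is therefore an inconsequential mixture of epimers.
- The dealkoxycarbonylation is placed after the dienone has been reduced, because a 4-allylcyclohexa-2,5-dienone is prone to Cope rearrangement and aromatisation on heating.
- The methyl enol ether is unmasked only after 1,2-reduction, when it is an ordinary acid-labile enol ether.

Step 1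
Reactants: 1 eugenol
Product: 2 O-triisopropylsilyl eugenol
Conditions: i-Pr3SiCl, imidazole, DMF, rt
Reagents that add atoms: triisopropylsilyl chloride, CC(C)[Si](Cl)(C(C)C)C(C)C
Why: Imidazole-promoted O-silylation masks the phenol for the organometallic and enolate steps, and the bulky silyl group shields the neighbouring ring carbon (future C11) in the next step.

Step 2
Reactants: 2 O-triisopropylsilyl eugenol
Product: 3 1-allyl-2-bromo-5-methoxy-4-(triisopropylsilyloxy)benzene
Conditions: NBS, MeCN, 0 °C → rt
Reagents that add atoms: N-bromosuccinimide, BrN1C(=O)CCC1=O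
Why: Electrophilic aromatic bromination should go para to the methoxy group (future C9), the only activated position not flanked by the silyl ether or by two substituents, and is faster in MeCN than attack on the allyl double bond.

Step 3
Reactants: 4 2-methoxybenzoyl chloride; 5 (R)-2-(methoxymethyl)pyrrolidine
Product: 6 N-(2-methoxybenzoyl)-(R)-2-(methoxymethyl)pyrrolidine
Conditions: Et3N, CH2Cl2, 0 °C → rt
Reagents that add atoms: none
Why: N-acylation of the secondary amine by the acid chloride (Schotten–Baumann type) installs the chiral auxiliary for the reductive alkylation.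

Step 4
Reactants: 6 N-(2-methoxybenzoyl)-(R)-2-(methoxymethyl)pyrrolidine
Product: 7 2-methoxy-1-methylcyclohexa-2,5-diene-1-carboxamide of 5 (quaternary C4, methyl β, carboxamide α)
Conditions: K, NH3(l)/THF, t-BuOH (1 equiv), −78 °C; then MeI, −78 °C
Reagents that add atoms: iodomethane, CI
Why: Asymmetric Birch reduction–alkylation of a chiral 2-methoxybenzamide: the dissolving metal gives the chelated amide enolate, which MeI should alkylate on the face not screened by the methoxymethyl arm, setting the C4 quaternary centre.

Step 5
Reactants: 7 Birch diene amide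
Product: 8 1-methyl-2-oxocyclohex-5-ene-1-carboxamide of 5 (C3 ketone, C5=C10 alkene)
Conditions: 1 M HCl, MeOH, rt
Reagents that add atoms: water, O
Why: Acid hydrolysis of the enol ether frees the C3 ketone, and the C5=C10 double bond cannot move into conjugation because C4 is quaternary.

Step 6
Reactants: 8 β,γ-unsaturated keto amide
Product: 9 3β-hydroxy amide (OH cis to the C4 methyl)
Conditions: (R)-Me-CBS oxazaborolidine (0.2 equiv), catecholborane, PhMe, −40 °C
Reagents that add atoms: none
Why: Corey–Bakshi–Shibata reduction under catalyst control, with quaternary C4 as the large and C2H2 as the small ketone substituent, should deliver hydride to the α face and give the 3β alcohol.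

Step 7
Reactants: 9 3β-hydroxy amide
Product: 10 3β-tert-butyldimethylsilyl ether
Conditions: t-BuMe2SiOTf, 2,6-lutidine, CH2Cl2, 0 °C
Reagents that add atoms: tert-butyldimethylsilyl triflate, CC(C)(C)[Si](C)(C)OS(=O)(=O)C(F)(F)F
Why: Silyl triflate silylation protects the hindered secondary alcohol next to the quaternary centre.

Step 8
Reactants: 10 3β-silyl ether
Product: 11 C1 enone (C1 ketone conjugated with C10=C5; 3β-OTBS, 4β-methyl, 4α-carboxamide)
Conditions: Rh2(cap)4 (cap = caprolactamate, 1 mol %), t-BuOOH, K2CO3, CH2Cl2, rt
Reagents that add atoms: tert-butyl hydroperoxide, CC(C)(C)OO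
Why: In this catalytic allylic C–H oxidation hydrogen abstraction is possible only at C1, the single allylic methylene of the C5=C10 alkene (C4 is quaternary), and the allylic radical should be trapped at C1 rather than at neopentyl C5, so the mixed peroxide collapses to the conjugated C1 enone.

Step 9
Reactants: 11 C1 enone
Product: 12 10-iodo enone
Conditions: I2, pyridine, CH2Cl2, rt
Reagents that add atoms: iodine, II
Why: α-Iodination of a cyclic enone by pyridine-mediated conjugate addition, iodination and elimination places the halogen on C10 for cross-coupling.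

Step 10
Reactants: 3 aryl bromide; 12 10-iodo enone
Product: 15 10-aryl enone (aryl = 2-allyl-4-methoxy-5-(triisopropylsilyloxy)phenyl), via aryllithium 13 (not isolated), via arylzinc chloride 14 (not isolated)
Conditions: 3, n-BuLi, THF, −78 °C; ZnCl2, −78 °C → rt; then 12, Pd2(dba)3 (2.5 mol %), SPhos (10 mol %), THF, 50 °C
Reagents that add atoms: none
Why: Bromine–lithium exchange at −78 °C outruns proton transfer from the benzylic allyl position, and Negishi cross-coupling of the arylzinc with the α-iodo enone forms the C9–C10 bond without touching the amide or silyl ethers.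

Step 11
Reactants: 15 10-aryl enone
Product: 16 1α-allylic alcohol (OH cis to the C4 carboxamide)
Conditions: (R)-Me-CBS oxazaborolidine (0.2 equiv), catecholborane, PhMe, −78 °C
Reagents that add atoms: none
Why: Corey–Bakshi–Shibata 1,2-reduction with the aryl-bearing vinyl carbon as the large substituent should deliver hydride to the β face under catalyst control, and catecholborane leaves the allyl group alone.

Step 12
Reactants: 16 1α-allylic alcohol
Product: 18 methyl (C5α)-acetate with C10(aryl)=C1 alkene, via ketene acetal 17 (not isolated)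
Conditions: MeC(OMe)3, EtCO2H (cat.), xylene, 140 °C
Reagents that add atoms: trimethyl orthoacetate, CC(OC)(OC)OC
Why: Johnson–Claisen rearrangement is suprafacial, so the α C1–O bond is traded for an α C5–C6 bond (C6 cis to C19), and the double bond moves to C10=C1 where it is needed next.

Step 13
Reactants: 18 Claisen ester
Product: 19 1β-iodo 19,10-lactone (aryl 10β, lactone oxygen 10α, iodine trans to it, CH2CO2Me 5α)
Conditions: I2, THF/H2O, rt
Reagents that add atoms: iodine, II; water, O
Why: Iodolactonisation through the amide oxygen, a far better neighbouring group than the C7 ester, is a 5-exo, Markovnikov attack on benzylic C10 that the C4 carboxamide can make only from the α face, so C10 is set by C4; hydrolysis of the iminium lactone releases the auxiliary.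

Step 14
Reactants: 19 iodolactone
Product: 20 Δ1-ene 19,10-lactone methyl ester
Conditions: DBU, PhMe, 80 °C
Reagents that add atoms: none
Why: Base-mediated anti-periplanar dehydroiodination can only use the axial hydrogen on C2 (C10 is quaternary) and gives the C1=C2 alkene, the standard way to the allylic lactone of this ring A type.

Step 15
Reactants: 20 Δ1-ene lactone methyl ester
Product: 21 mixed methyl 2-(trimethylsilyl)ethyl malonate, phenol still silylated
Conditions: LiN(i-Pr)2 (2.2 equiv), THF, −78 °C; then 4-nitrophenyl 2-(trimethylsilyl)ethyl carbonate, −78 → −40 °C; AcOH quench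
Reagents that add atoms: 4-nitrophenyl 2-(trimethylsilyl)ethyl carbonate, C[Si](C)(C)CCOC(=O)Oc1ccc(cc1)[N+](=O)[O-]
Why: Claisen-type C-acylation of the only enolisable position (the lactone has no α-hydrogen) builds the malonate, and the second equivalent of base absorbs the more acidic product.

Step 16
Reactants: 21 silyl-protected malonate
Product: 22 phenol (key-step precursor)
Conditions: Bu4NF (1.05 equiv), AcOH (1.1 equiv), THF, −20 °C
Reagents that add atoms: none
Why: Buffered fluoride desilylation removes an aryl silyl ether within minutes at low temperature, far faster than it attacks the hindered secondary silyl ether or the 2-(trimethylsilyl)ethyl ester.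

Step 17
Reactants: 22 phenol malonate
Product: 23 tetracyclic cross-conjugated dienone (C8 quaternary, natural configuration)
Conditions: PhI(OAc)2 (1.1 equiv), NaHCO3, (CF3)2CHOH, −20 → 0 °C
Reagents that add atoms: none
Why: Ligand exchange of the phenol on trivalent iodine gives an aryloxy(phenyl)iodine acetate that behaves as a phenoxenium equivalent in the ionising, non-nucleophilic solvent; the enol(ate) of the tethered malonate bonds to C8, para to oxygen, with loss of PhI and acetate, and because C8 already carries the allyl group the ring cannot regain aromaticity. The closest known reaction type is the hypervalent-iodine oxidative dearomatisation of para-substituted phenols by tethered carbon nucleophiles such as 1,3-dicarbonyls, allylsilanes and silyl enol ethers. Ring B (C5–C6–C8–C9–C10) closes as a five-membered ring onto the arene carbon next to the tether anchor, the same ring-forming geometry as a Friedel–Crafts cyclisation to an indane (formally 5-exo-trig on the C8=C14 bond of the cation). The new stereocentre C8 is controlled by C10: in the reactive rotamer about C9–C10 the lactone oxygen, the least demanding of the three substituents on C10, lies in the arene plane beside C11–H, so C5 with its malonate sits over one face of C8 and C1 under the other, and C6 bonds on the face that gives the natural configuration. The step needs site selectivity (C8 and not the free ortho carbon C11, which would give a rearomatised indane) and face selectivity; both should follow from that rotamer, because reaching C11 would force O10 or C1 to eclipse the allyl-bearing side of the ring, and from the para-alkyl carbon carrying the largest share of the positive charge, while buffering and low temperature hold back external nucleophiles at C13 and acid-promoted allyl migration.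

Step 18
Reactants: 23 tetracyclic dienone
Product: 26 saturated ring C diosphenol diester (C9–H on the allyl-bearing face), via dienol 24 (not isolated), via acyloin 25 (not isolated)
Conditions: NaBH4, CeCl3·7H2O, MeOH, −78 °C; aq. oxalic acid, THF, 0 °C; then DBU (0.2 equiv), CH2Cl2, rt, argon
Reagents that add atoms: water, O
Why: Luche 1,2-reduction turns the dienone into a dienol whose methyl enol ether is then an ordinary acid-labile one, mild hydrolysis gives the β,γ-unsaturated α-ketol, and base-mediated enediol tautomerisation (a downhill internal redox isomerisation of an allylic carbinol to a 1,2-dione enol) moves the hydrogen to C9, where protonation should occur on the allyl-bearing face, opposite the C6 diester, to give the cis B/C ring fusion that is also favoured at equilibrium.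

Step 19
Reactants: 26 diosphenol diester
Product: 27 mono 2-(trimethylsilyl)ethyl ester, mixture of C6 epimers
Conditions: LiCl, H2O, DMF, 130 °C
Reagents that add atoms: none
Why: Krapcho dealkoxycarbonylation: chloride attacks only the methyl ester by SN2, the carboxylate loses CO2 and the ester enolate is protonated; ring C is no longer a 4-allyl dienone, so heating is safe at this stage.

Step 20
Reactants: 27 C6 epimer mixture
Product: 28 6-epimer with the ester trans to C4 (H5/H6 trans, as in the target)
Conditions: t-BuOK (1.3 equiv), t-BuOH/THF, 0 °C → rt, argon; AcOH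
Reagents that add atoms: none
Why: Base-mediated epimerisation through the ester enolate should funnel C6 to the thermodynamically preferred arrangement with the ester trans to the quaternary C4, while the diosphenol is held as its enolate and the bulky alkoxide does not attack the esters.

Step 21
Reactants: 28 diosphenol mono ester
Product: 30 C12=C13 enediol bis(dimethylphenylsilyl) ether, via silyloxy enone 29 (not isolated)
Conditions: [(Ph3P)CuH]6 (5 mol %), PhMe2SiH (3 equiv), PhMe, rt
Reagents that add atoms: dimethylphenylsilane, C[SiH](C)c1ccccc1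
Why: Copper hydride catalysis first silylates the acidic enol OH with loss of H2 (dehydrogenative silylation) and then adds hydride to C11 and silicon to O13 (1,4-hydrosilylation of the 2-silyloxy enone), which fixes the enol ether as C12=C13 without base and leaves isolated alkenes, esters and the lactone untouched.

Step 22
Reactants: 30 enediol bis(silyl) ether
Product: 31 pentacyclic 12-ketone with ring D closed (C13–OSiMe2Ph, C16=C17 methylene)
Conditions: Pd(OAc)2 (1.1 equiv), MeCN, rt
Reagents that add atoms: none
Why: Pd(OAc)2-mediated cycloalkenylation of a silyl enol ether (Saegusa-type oxidative carbocyclisation used for bicyclo[3.2.1]octanes): divalent palladium activates the terminal alkene, C13 attacks C16 in a 5-exo closure that is possible only on the allyl-bearing face and so sets C13, β-hydride loss from C16 gives the exocyclic methylene, and loss of the O12 silyl group leaves the C12 ketone with O13 still silylated.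

Step 23
Reactants: 31 12-ketone
Product: 32 12-alcohol (OH cis to O13, anti to the C15–C16 bridge)
Conditions: NaBH4, MeOH/THF, −40 °C
Reagents that add atoms: none
Why: Borohydride reduction under steric approach control should deliver hydride from the face of ring C that carries the two-carbon bridge (its C16 is flat), because the opposite face is screened by the axial C9–C10 bond and ring A, giving the axial alcohol of the target.

Step 24
Reactants: 32 protected target gibberellin
Product: 33 target gibberellin (number 87 of the gibberellin A series)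
Conditions: TASF (4 equiv), DMF, 0 °C → rt; dilute aq. HCl to pH 3
Reagents that add atoms: none
Why: Fluoride cleaves both silyl ethers and triggers β-elimination of the 2-(trimethylsilyl)ethyl ester to ethylene and Me3SiF, so the C7 acid and the three hydroxyls are freed in one near-neutral operation that avoids the hydrolytic conditions the Δ1-ene 19,10-lactone does not tolerate.

Compound list
1 | eugenol (4-allyl-2-methoxyphenol) | C=CCc1ccc(O)c(OC)c1 | starting material
2 | O-triisopropylsilyl eugenol | C=CCc1ccc(O[Si](C(C)C)(C(C)C)C(C)C)c(OC)c1 | intermediate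
3 | 1-allyl-2-bromo-5-methoxy-4-(triisopropylsilyloxy)benzene | C=CCc1cc(OC)c(O[Si](C(C)C)(C(C)C)C(C)C)cc1Br | intermediate
4 | 2-methoxybenzoyl chloride | COc1ccccc1C(Cl)=O | starting material
5 | (R)-2-(methoxymethyl)pyrrolidine | COC[C@H]1CCCN1 | starting material
6 | N-(2-methoxybenzoyl)-(R)-2-(methoxymethyl)pyrrolidine | COC[C@H]1CCCN1C(=O)c1ccccc1OC | intermediate
7 | 2-methoxy-1-methylcyclohexa-2,5-diene-1-carboxamide of 5 (C4 quaternary, methyl β) | COC1=CCC=C[C@]1(C)C(=O)N1CCC[C@@H]1COC | intermediate
8 | 1-methyl-2-oxocyclohex-5-ene-1-carboxamide of 5 (C3 ketone, C5=C10 alkene) | O=C1CCC=C[C@]1(C)C(=O)N1CCC[C@@H]1COC | intermediate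
9 | 3β-hydroxy amide (OH cis to C4 methyl) | O[C@H]1CCC=C[C@]1(C)C(=O)N1CCC[C@@H]1COC | intermediate
10 | 3β-tert-butyldimethylsilyl ether of 9 | CC(C)(C)[Si](C)(C)O[C@H]1CCC=C[C@]1(C)C(=O)N1CCC[C@@H]1COC | intermediate
11 | C1 enone (C10=C5; 3β-OTBS, 4β-methyl, 4α-carboxamide) | O=C1C[C@H](O[Si](C)(C)C(C)(C)C)[C@@](C)(C(=O)N2CCC[C@@H]2COC)C=C1 | intermediate
12 | 10-iodo enone | O=C1C[C@H](O[Si](C)(C)C(C)(C)C)[C@@](C)(C(=O)N2CCC[C@@H]2COC)C=C1I | intermediate
13 | 2-allyl-4-methoxy-5-(triisopropylsilyloxy)phenyllithium (not isolated) | [Li]c1cc(O[Si](C(C)C)(C(C)C)C(C)C)c(OC)cc1CC=C | intermediate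
14 | corresponding arylzinc chloride (not isolated) | Cl[Zn]c1cc(O[Si](C(C)C)(C(C)C)C(C)C)c(OC)cc1CC=C | intermediate
15 | 10-aryl enone | O=C1C[C@H](O[Si](C)(C)C(C)(C)C)[C@@](C)(C(=O)N2CCC[C@@H]2COC)C=C1c1cc(O[Si](C(C)C)(C(C)C)C(C)C)c(OC)cc1CC=C | intermediate
16 | 1α-allylic alcohol (OH cis to the C4 carboxamide) | O[C@H]1C[C@H](O[Si](C)(C)C(C)(C)C)[C@@](C)(C(=O)N2CCC[C@@H]2COC)C=C1c1cc(O[Si](C(C)C)(C(C)C)C(C)C)c(OC)cc1CC=C | intermediate
17 | mixed methyl ketene acetal of 16 (not isolated) | C=C(OC)O[C@H]1C[C@H](O[Si](C)(C)C(C)(C)C)[C@@](C)(C(=O)N2CCC[C@@H]2COC)C=C1c1cc(O[Si](C(C)C)(C(C)C)C(C)C)c(OC)cc1CC=C | intermediate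
18 | methyl (C5α)-acetate with C10(aryl)=C1 alkene | COC(=O)C[C@H]1C(c2cc(O[Si](C(C)C)(C(C)C)C(C)C)c(OC)cc2CC=C)=CC[C@H](O[Si](C)(C)C(C)(C)C)[C@@]1(C)C(=O)N1CCC[C@@H]1COC | intermediate
19 | 1β-iodo 19,10-lactone (aryl 10β, lactone O 10α) | C=CCc1cc(OC)c(O[Si](C(C)C)(C(C)C)C(C)C)cc1[C@@]12[C@H](I)C[C@H](O[Si](C)(C)C(C)(C)C)[C@@](C)(C(=O)O1)[C@H]2CC(=O)OC | intermediate
20 | Δ1-ene 19,10-lactone methyl ester | C=CCc1cc(OC)c(O[Si](C(C)C)(C(C)C)C(C)C)cc1[C@@]12C=C[C@H](O[Si](C)(C)C(C)(C)C)[C@@](C)(C(=O)O1)[C@H]2CC(=O)OC | intermediate
21 | mixed methyl 2-(trimethylsilyl)ethyl malonate, aryl silyl ether (C6 epimers) | C=CCc1cc(OC)c(O[Si](C(C)C)(C(C)C)C(C)C)cc1[C@@]12C=C[C@H](O[Si](C)(C)C(C)(C)C)[C@@](C)(C(=O)O1)[C@H]2C(C(=O)OC)C(=O)OCC[Si](C)(C)C | intermediate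
22 | aryl-substituted ring A lactone malonate with free C12 phenol (key-step precursor; C6 epimers) | C=CCc1cc(OC)c(O)cc1[C@@]12C=C[C@H](O[Si](C)(C)C(C)(C)C)[C@@](C)(C(=O)O1)[C@H]2C(C(=O)OC)C(=O)OCC[Si](C)(C)C | intermediate
23 | tetracyclic cross-conjugated dienone (key-step product; C6 epimers) | C=CC[C@]23C=C(OC)C(=O)C=C2[C@@]12C=C[C@H](O[Si](C)(C)C(C)(C)C)[C@@](C)(C(=O)O1)[C@H]2C3(C(=O)OC)C(=O)OCC[Si](C)(C)C | intermediate
24 | C12 dienol (not isolated) | C=CC[C@]23C=C(OC)C(O)C=C2[C@@]12C=C[C@H](O[Si](C)(C)C(C)(C)C)[C@@](C)(C(=O)O1)[C@H]2C3(C(=O)OC)C(=O)OCC[Si](C)(C)C | intermediate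
25 | 13-oxo-12-hydroxy Δ9(11) α-ketol (not isolated) | C=CC[C@]23CC(=O)C(O)C=C2[C@@]12C=C[C@H](O[Si](C)(C)C(C)(C)C)[C@@](C)(C(=O)O1)[C@H]2C3(C(=O)OC)C(=O)OCC[Si](C)(C)C | intermediate
26 | ring C diosphenol diester (C9–H cis to allyl) | C=CC[C@]23CC(=O)C(O)=C[C@H]2[C@@]12C=C[C@H](O[Si](C)(C)C(C)(C)C)[C@@](C)(C(=O)O1)[C@H]2C3(C(=O)OC)C(=O)OCC[Si](C)(C)C | intermediate
27 | diosphenol mono 2-(trimethylsilyl)ethyl ester, C6 epimer mixture | C=CC[C@]23CC(=O)C(O)=C[C@H]2[C@@]12C=C[C@H](O[Si](C)(C)C(C)(C)C)[C@@](C)(C(=O)O1)[C@H]2C3C(=O)OCC[Si](C)(C)C | intermediate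
28 | diosphenol mono ester, natural C6 (ester trans to C4) | C=CC[C@]23CC(=O)C(O)=C[C@H]2[C@@]12C=C[C@H](O[Si](C)(C)C(C)(C)C)[C@@](C)(C(=O)O1)[C@H]2[C@@H]3C(=O)OCC[Si](C)(C)C | intermediate
29 | 12-O-dimethylphenylsilyl enone (not isolated) | C=CC[C@]23CC(=O)C(O[Si](C)(C)c4ccccc4)=C[C@H]2[C@@]12C=C[C@H](O[Si](C)(C)C(C)(C)C)[C@@](C)(C(=O)O1)[C@H]2[C@@H]3C(=O)OCC[Si](C)(C)C | intermediate
30 | C12=C13 enediol bis(dimethylphenylsilyl) ether | C=CC[C@]23CC(O[Si](C)(C)c4ccccc4)=C(O[Si](C)(C)c4ccccc4)C[C@H]2[C@@]12C=C[C@H](O[Si](C)(C)C(C)(C)C)[C@@](C)(C(=O)O1)[C@H]2[C@@H]3C(=O)OCC[Si](C)(C)C | intermediate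
31 | pentacyclic 12-ketone, 13-O-silyl, 16-methylene | C=C1C[C@]23C[C@@]1(O[Si](C)(C)c4ccccc4)C(=O)C[C@H]2[C@@]12C=C[C@H](O[Si](C)(C)C(C)(C)C)[C@@](C)(C(=O)O1)[C@H]2[C@@H]3C(=O)OCC[Si](C)(C)C | intermediate
32 | 12-alcohol (cis to O13), fully protected target gibberellin | C=C1C[C@]23C[C@@]1(O[Si](C)(C)c4ccccc4)[C@@H](O)C[C@H]2[C@@]12C=C[C@H](O[Si](C)(C)C(C)(C)C)[C@@](C)(C(=O)O1)[C@H]2[C@@H]3C(=O)OCC[Si](C)(C)C | intermediate
33 | target gibberellin (number 87 of the gibberellin A series; 3β,12,13-trihydroxy Δ1-ene 19,10-lactone 7-acid) | C=C1C[C@]23C[C@@]1(O)[C@@H](O)C[C@H]2[C@@]12C=C[C@H](O)[C@@](C)(C(=O)O1)[C@H]2[C@@H]3C(=O)O | target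

Total step count: 24. Longest linear sequence: 22 steps (steps 3–24); the aryl branch (steps 1–2) joins at step 10.

Steps most likely to fail

Step 17. The oxidation may be diverted by attack of the malonate at the free ortho carbon C11 with rearomatisation, by capture of the cation at C13 by acetate or solvent, by poor facial selectivity at C8, or by acid-promoted migration of the allyl group in the product. The fallback makes the same C6–C8 bond with the oxidation level carried by the malonate carbon instead of the phenol. It sets out from 21, which is brominated at the malonate carbon (NaH, NBS, THF, 0 °C) to the bromomalonate F1. Fluoride (Bu4NF, THF, −40 °C) then frees the phenoxide, which should reduce the tethered tertiary bromomalonate by single-electron transfer; the malonyl radical bonds to the para carbon C8 of the phenoxyl partner, the pathway followed by halogen-mediated oxidative couplings of two carbanions. This is a dearomatisation under basic conditions without an external oxidant, and it returns to the route at 23.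

Step 22. The enediol ether may be lost to protodesilylation by the acetic acid that forms, to Saegusa-type dehydrogenation towards C14, or to 6-exo closure from C12; divalent palladium might also start to transpose the allylic lactone. The fallback replaces carbopalladation by one-electron oxidation. It sets out from 30, which is treated with Cu(OTf)2 and Cu2O in MeCN at 0 °C (oxidative cyclisation of unsaturated silyl enol ethers). The radical cation closes 5-exo from C13 onto C16, and divalent copper oxidises the primary C17 radical to the exocyclic alkene. It returns at 31 and makes no further compound, F0.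

Step 23. Facial selectivity may be poor or reversed, with hydride arriving from the face syn to C10 and giving the 12-epimeric (equatorial) alcohol F2. The fallback inverts C12 instead of reducing again. It sets out from 31 and goes through F2, which is converted into the triflate F3 (Tf2O, pyridine, CH2Cl2, −20 °C). The triflate is displaced by Bu4NNO2 in DMF (Lattrell–Dax inversion) from the very face that the reduction has then shown to be accessible. The nitrite ester F4 hydrolyses on aqueous work-up, and the fallback returns at 32.

Further compounds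
F1 | step 17 | bromomalonate of 21 (bromine on C6) | C=CCc1cc(OC)c(O[Si](C(C)C)(C(C)C)C(C)C)cc1[C@@]12C=C[C@H](O[Si](C)(C)C(C)(C)C)[C@@](C)(C(=O)O1)[C@H]2C(Br)(C(=O)OC)C(=O)OCC[Si](C)(C)C
F0 | step 22 | none | none
F2 | step 23 | 12-epimer of 32 (OH trans to O13) | C=C1C[C@]23C[C@@]1(O[Si](C)(C)c4ccccc4)[C@H](O)C[C@H]2[C@@]12C=C[C@H](O[Si](C)(C)C(C)(C)C)[C@@](C)(C(=O)O1)[C@H]2[C@@H]3C(=O)OCC[Si](C)(C)C
F3 | step 23 | 12-triflate of F2 | C=C1C[C@]23C[C@@]1(O[Si](C)(C)c4ccccc4)[C@H](OS(=O)(=O)C(F)(F)F)C[C@H]2[C@@]12C=C[C@H](O[Si](C)(C)C(C)(C)C)[C@@](C)(C(=O)O1)[C@H]2[C@@H]3C(=O)OCC[Si](C)(C)C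
F4 | step 23 | inverted 12-nitrite ester (O cis to O13) | C=C1C[C@]23C[C@@]1(O[Si](C)(C)c4ccccc4)[C@@H](ON=O)C[C@H]2[C@@]12C=C[C@H](O[Si](C)(C)C(C)(C)C)[C@@](C)(C(=O)O1)[C@H]2[C@@H]3C(=O)OCC[Si](C)(C)C
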